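**Retrosynthetic overview** (flavanone numbering: ring C = O1, C2, C3, C4, C4a, C8a; ring A = C4a, C5–C8, C8a)

1. 22 ⇐ 21 (desilylation). Ring A of 21 is opened by a Danheiser-type benzannulation transform (C4a–C5 by 6π closure; C5–C6 and C7–C8 by ketene–ynol ether [2+2]) to acid 15 (as ketene 17) and ynol ether 14; the ring construction itself places 5-OH, 6-prenyl, 7-OMe and 8-prenyl.
2. Ring C of 15/11 is disconnected at C4–C4a and O1–C8a to the four-membered lactone 5 (O1, C2, C3, C4) and the dianion of keto ester 8 (C4a, C8a, C8, C5): a two-atom ring expansion, 4 → 6.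
3. Enabling feature: O1–C2–C3–C4 is a β-hydroxy acid (aldol) unit, so it can be held as a β-lactone with a strained O1–C4 acyl–oxygen bond. C4 and C8a are 1,3-related oxygen-bearing carbons across C4a, so a CH2–C(=O) unit (C4a–C8a) can be inserted into O1–C4 by acylation at C4a and return of O1 to C8a. Ring C results as the vinylogous ester O1–C8a=C4a–C4=O.
4. Lactone 5 comes from vanillin (1) by silylation and a catalytic asymmetric ketene–aldehyde [2+2] cycloaddition that sets C2; 8 and 14 each come in one step from prenyl bromide.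
5. Order of ring formation: oxetanone (step 2) → ring C by ring expansion (step 4) → transient cyclobutenone → ring A by electrocyclic ring expansion (step 7).

Key step: step 4

Assumption: the quinidine-derived silyl ether is taken as the catalyst antipode that delivers the (S)-lactone; if a test reaction shows the opposite sense, the quinine-derived pseudoenantiomer is used with no other change. Centres that later become sp2 carbons of ring A (the ester α-carbon of 8, 10, 11, 15, 16; C4 of 18; C4a of 20) form as mixtures and are left unspecified.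

**Route**

Step 1
Reactants: 1 vanillin (4-hydroxy-3-methoxybenzaldehyde)
Product: 2 3-methoxy-4-(triisopropylsilyloxy)benzaldehyde
Conditions: TIPSCl, imidazole, DMF, rt
Reagents that add atoms: triisopropylsilyl chloride (TIPSCl), CC(C)[Si](Cl)(C(C)C)C(C)C
Why: Standard silylation of a phenol; the TIPS ether should tolerate the lithium dianion, Pd(0), the acid chloride stage and 100 °C, and comes off with buffered fluoride at the end.

Step 2
Reactants: 2 3-methoxy-4-(triisopropylsilyloxy)benzaldehyde; 3 acetyl chloride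
Product: 5 (4S)-4-[3-methoxy-4-(triisopropylsilyloxy)phenyl]oxetan-2-one, via ketene 4 (not isolated)
Conditions: iPr2NEt, O-trimethylsilylquinidine (10 mol%), LiClO4, CH2Cl2/Et2O, −78 °C, slow addition of 3
Reagents that add atoms: none
Why: Catalytic asymmetric ketene–aldehyde [2+2] cycloaddition (cinchona alkaloid nucleophilic catalysis with a lithium Lewis acid): the alkaloid-bound ammonium enolate of 4 adds to one face of the aldehyde and closes to the lactone, so the catalyst sets the stereocentre (later C2) as (S).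

Step 3
Reactants: 6 allyl acetoacetate (prop-2-en-1-yl 3-oxobutanoate); 7 prenyl bromide (1-bromo-3-methylbut-2-ene)
Product: 8 allyl 2-acetyl-5-methylhex-4-enoate (racemic)
Conditions: K2CO3, acetone, reflux
Reagents that add atoms: none
Why: C-alkylation of a β-keto ester enolate by an allylic bromide (SN2), which puts the future C8 prenyl group in place.

Step 4
Reactants: 8 allyl 2-acetyl-5-methylhex-4-enoate (2.2 equiv); 5 (4S)-4-[3-methoxy-4-(triisopropylsilyloxy)phenyl]oxetan-2-one
Product: 11 allyl 2-{(2S)-2-[3-methoxy-4-(triisopropylsilyloxy)phenyl]-4-oxo-3,4-dihydro-2H-pyran-6-yl}-5-methylhex-4-enoate (epimers at the ester α-carbon), via dilithium dienolate 9 (not isolated), via open-chain hydroxy diketo ester 10 (not isolated)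
Conditions: LDA (2 equiv per 8), THF, −78 → 0 °C; then 5, −78 → −40 °C; AcOH; then p-TsOH·H2O (5 mol%), CH2Cl2, 0 °C → rt
Reagents that add atoms: none
Why: The terminal carbanion (C4a) of dianion 9 attacks the strained acyl carbon C4 of 5 (Claisen-type acyl substitution with acyl–oxygen cleavage), so the O1–C4 bond opens to the C2 alkoxide while the new 1,3-diketone is held as its enolate, which blocks retro-aldol cleavage. After the acetic acid quench, acid catalysis returns O1 to the ketone carbon C8a (6-exo-trig hemiketalisation) and dehydration gives the vinylogous ester O1–C8a=C4a–C4=O. The net result is insertion of C4a–C8a into the O1–C4 bond, a ring expansion of the oxetanone (O1, C2, C3, C4) to the six-membered ring C. The closest known reaction types are the acylation of lithium ester enolates and β-keto ester dianions by lactones and the acid cyclodehydration of δ-hydroxy-β-diketones to 2,3-dihydro-4H-pyran-4-ones. No ring stereocentre is created: C2 keeps the (S) configuration of 5 because its C–O bond is never broken, and the side-chain centre forms as a mixture that becomes sp2 (C8) in step 7. The step needs attack at the acyl carbon and not at benzylic C2 (secured by the hard lithium carbanion at −78 °C), reaction through the methyl terminus of the dianion (its more basic site), and closure of O1 onto C8a, the only carbonyl that gives a six-membered ring.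

Step 5
Reactants: 12 chloroacetaldehyde dimethyl acetal (2-chloro-1,1-dimethoxyethane); 7 prenyl bromide
Product: 14 1-methoxy-5-methylhex-4-en-1-yne, via sodium methoxyacetylide 13 (not isolated)
Conditions: NaNH2 (3 equiv), liq. NH3, −33 °C; then 7
Reagents that add atoms: none
Why: Twofold elimination (HCl and MeOH) from the chloroacetal gives the alkoxyacetylide, which is alkylated in liquid ammonia by the allylic bromide (SN2), the classical route to 1-alkoxyalk-1-ynes.

Step 6
Reactants: 11 allyl 2-{(2S)-2-[3-methoxy-4-(triisopropylsilyloxy)phenyl]-4-oxo-3,4-dihydro-2H-pyran-6-yl}-5-methylhex-4-enoate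
Product: 15 2-{(2S)-2-[3-methoxy-4-(triisopropylsilyloxy)phenyl]-4-oxo-3,4-dihydro-2H-pyran-6-yl}-5-methylhex-4-enoic acid
Conditions: Pd(PPh3)4 (5 mol%), sodium p-toluenesulfinate, THF/MeOH, rt; cold 1 M HCl work-up
Reagents that add atoms: none
Why: Tsuji–Trost deallylation: Pd(0) ionises the allyl ester and the sulfinate takes the allyl group as a sulfone, a neutral and non-basic ester cleavage that should leave the vinylogous ester, the silyl ether, the prenyl group and C2 untouched.

Step 7
Reactants: 15 2-{(2S)-2-[3-methoxy-4-(triisopropylsilyloxy)phenyl]-4-oxo-3,4-dihydro-2H-pyran-6-yl}-5-methylhex-4-enoic acid; 14 1-methoxy-5-methylhex-4-en-1-yne (3 equiv)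
Product: 21 (2S)-5-hydroxy-7-methoxy-2-[3-methoxy-4-(triisopropylsilyloxy)phenyl]-6,8-bis(3-methylbut-2-en-1-yl)chroman-4-one, via acid chloride 16 (not isolated), via ketene 17 (not isolated), via cyclobutenone 18 (not isolated), via dienylketene 19 (not isolated), via cyclohexadienone 20 (not isolated)
Conditions: 1-chloro-N,N,2-trimethylpropenylamine, CH2Cl2, 0 °C; then 14, Et3N (1.05 equiv), toluene, 0 → 25 °C; then 100 °C
Reagents that add atoms: none
Why: Danheiser-type benzannulation entered at the ketene stage: ketene 17 (by dehydrochlorination of 16) undergoes regioselective [2+2] cycloaddition with ynol ether 14 (its nucleophilic carbon bonds to the ketene carbonyl carbon) to the 4-alkenylcyclobutenone 18, whose 4π ring opening gives dienylketene 19; 6π electrocyclisation onto C4a of the pyranone C4a=C8a bond and tautomerisation of 20 give the phenol, so that 5-OH, 6-prenyl, 7-OMe and 8-prenyl are placed by the ring construction under neutral thermal conditions that do not touch C2.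

Step 8
Reactants: 21 (2S)-5-hydroxy-7-methoxy-2-[3-methoxy-4-(triisopropylsilyloxy)phenyl]-6,8-bis(3-methylbut-2-en-1-yl)chroman-4-one
Product: 22 (2S)-5-hydroxy-2-(4-hydroxy-3-methoxyphenyl)-7-methoxy-6,8-bis(3-methylbut-2-en-1-yl)chroman-4-one (target)
Conditions: TBAF, AcOH (1:1), THF, 0 °C
Reagents that add atoms: none
Why: Fluoride cleaves the aryl silyl ether, and buffering with acetic acid keeps the medium non-basic so that ring C should not open to the chalcone and C2 stays (S).

**Compound list**

1 | vanillin | COc1cc(C=O)ccc1O | starting material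
2 | 3-methoxy-4-(triisopropylsilyloxy)benzaldehyde | COc1cc(C=O)ccc1O[Si](C(C)C)(C(C)C)C(C)C | intermediate
3 | acetyl chloride | CC(Cl)=O | starting material
4 | ketene | C=C=O | intermediate
5 | (4S)-4-[3-methoxy-4-(triisopropylsilyloxy)phenyl]oxetan-2-one | O=C1C[C@@H](c2ccc(O[Si](C(C)C)(C(C)C)C(C)C)c(OC)c2)O1 | intermediate
6 | allyl acetoacetate | CC(=O)CC(=O)OCC=C | starting material
7 | prenyl bromide | CC(C)=CCBr | starting material
8 | allyl 2-acetyl-5-methylhex-4-enoate (racemic) | CC(=O)C(CC=C(C)C)C(=O)OCC=C | intermediate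
9 | dilithium dienolate (1,3-dianion) of 8 | [Li+].[Li+].C=C([O-])C(CC=C(C)C)=C([O-])OCC=C | intermediate
10 | allyl (7S)-7-hydroxy-7-[3-methoxy-4-(triisopropylsilyloxy)phenyl]-2-(3-methylbut-2-en-1-yl)-3,5-dioxoheptanoate (C2 epimers, keto form shown) | C=CCOC(=O)C(CC=C(C)C)C(=O)CC(=O)C[C@H](O)c1ccc(O[Si](C(C)C)(C(C)C)C(C)C)c(OC)c1 | intermediate
11 | allyl 2-{(2S)-2-[3-methoxy-4-(triisopropylsilyloxy)phenyl]-4-oxo-3,4-dihydro-2H-pyran-6-yl}-5-methylhex-4-enoate (epimers at the ester α-carbon) | C=CCOC(=O)C(CC=C(C)C)C1=CC(=O)C[C@@H](c2ccc(O[Si](C(C)C)(C(C)C)C(C)C)c(OC)c2)O1 | intermediate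
12 | chloroacetaldehyde dimethyl acetal | COC(CCl)OC | starting material
13 | sodium methoxyacetylide | [Na+].[C-]#COC | intermediate
14 | 1-methoxy-5-methylhex-4-en-1-yne | COC#CCC=C(C)C | intermediate
15 | 2-{(2S)-2-[3-methoxy-4-(triisopropylsilyloxy)phenyl]-4-oxo-3,4-dihydro-2H-pyran-6-yl}-5-methylhex-4-enoic acid (α-epimers) | OC(=O)C(CC=C(C)C)C1=CC(=O)C[C@@H](c2ccc(O[Si](C(C)C)(C(C)C)C(C)C)c(OC)c2)O1 | intermediate
16 | acid chloride of 15 | ClC(=O)C(CC=C(C)C)C1=CC(=O)C[C@@H](c2ccc(O[Si](C(C)C)(C(C)C)C(C)C)c(OC)c2)O1 | intermediate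
17 | 2-{(2S)-2-[3-methoxy-4-(triisopropylsilyloxy)phenyl]-4-oxo-3,4-dihydro-2H-pyran-6-yl}-5-methylhexa-1,4-dien-1-one (ketene) | O=C=C(CC=C(C)C)C1=CC(=O)C[C@@H](c2ccc(O[Si](C(C)C)(C(C)C)C(C)C)c(OC)c2)O1 | intermediate
18 | 3-methoxy-2,4-bis(3-methylbut-2-en-1-yl)-4-{(2S)-2-[3-methoxy-4-(triisopropylsilyloxy)phenyl]-4-oxo-3,4-dihydro-2H-pyran-6-yl}cyclobut-2-en-1-one (C4 epimers) | COC1=C(CC=C(C)C)C(=O)C1(CC=C(C)C)C2=CC(=O)C[C@@H](c3ccc(O[Si](C(C)C)(C(C)C)C(C)C)c(OC)c3)O2 | intermediate
19 | dienylketene from ring opening of 18 (pyranonyl group cis to the ketene-bearing carbon in the reacting isomer) | O=C=C(CC=C(C)C)C(OC)=C(CC=C(C)C)C1=CC(=O)C[C@@H](c2ccc(O[Si](C(C)C)(C(C)C)C(C)C)c(OC)c2)O1 | intermediate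
20 | (2S)-7-methoxy-2-[3-methoxy-4-(triisopropylsilyloxy)phenyl]-6,8-bis(3-methylbut-2-en-1-yl)-2,3-dihydro-4aH-chromene-4,5-dione (cyclohexa-2,4-dienone tautomer of 21) | O=C1C(CC=C(C)C)=C(OC)C(CC=C(C)C)=C2O[C@H](c3ccc(O[Si](C(C)C)(C(C)C)C(C)C)c(OC)c3)CC(=O)C12 | intermediate
21 | (2S)-5-hydroxy-7-methoxy-2-[3-methoxy-4-(triisopropylsilyloxy)phenyl]-6,8-bis(3-methylbut-2-en-1-yl)chroman-4-one | COc1cc([C@@H]2CC(=O)c3c(O)c(CC=C(C)C)c(OC)c(CC=C(C)C)c3O2)ccc1O[Si](C(C)C)(C(C)C)C(C)C | intermediate
22 | (2S)-5-hydroxy-2-(4-hydroxy-3-methoxyphenyl)-7-methoxy-6,8-bis(3-methylbut-2-en-1-yl)chroman-4-one | COc1cc([C@@H]2CC(=O)c3c(O)c(CC=C(C)C)c(OC)c(CC=C(C)C)c3O2)ccc1O | target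

**Step count**

Total: 8 steps. Longest linear sequence: 6 steps (1 → 2 → 5 → 11 → 15 → 21 → 22; steps 1, 2, 4, 6, 7, 8).

**Steps most likely to fail**

Step 7. The ketene may dimerise or be captured by chloride or amine faster than it undergoes [2+2] addition with the ynol ether. The electrocyclic opening of the cyclobutenone may stall. Residual base at 100 °C may open ring C by retro-oxa-Michael reaction, with loss of configuration at C2. The fallback sets out from 15, replaces the pericyclic ring construction by a Claisen/Dieckmann folding of a poly-β-carbonyl chain, and returns at 21. Acid 15 is activated with carbonyldiimidazole to the acyl imidazole of 15 F1. F1 acylates the magnesium salt of methyl hydrogen (3-methylbut-2-en-1-yl)malonate with loss of CO2 (decarboxylative Claisen condensation) to methyl 2,4-bis(3-methylbut-2-en-1-yl)-3-oxo-4-{(2S)-2-[3-methoxy-4-(triisopropylsilyloxy)phenyl]-4-oxo-3,4-dihydro-2H-pyran-6-yl}butanoate F2. Mild base (DBU, THF, 0 °C) should close ring A by Dieckmann attack of C4a on the methyl ester and enolisation, giving (2S)-5,7-dihydroxy-2-[3-methoxy-4-(triisopropylsilyloxy)phenyl]-6,8-bis(3-methylbut-2-en-1-yl)chroman-4-one F3. Methylation with trimethylsilyldiazomethane should take the free 7-OH and spare the hydrogen-bonded 5-OH, giving 21.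

Step 4. The carbanion may attack the benzylic carbon of the lactone (alkyl–oxygen cleavage). It may instead remove a proton at C3 of the lactone, which leads to β-elimination. During the acid ring closure, dehydration and re-addition at C2 may erode the enantiomeric purity. The fallback sets out from 5, separates ring opening from C–C bond formation, and returns at 11. Lactone 5 is opened with N,O-dimethylhydroxylamine (Me2AlCl, CH2Cl2) to (3S)-3-hydroxy-N-methoxy-N-methyl-3-[3-methoxy-4-(triisopropylsilyloxy)phenyl]propanamide F4. The alcohol is silylated (TESCl, imidazole) to the triethylsilyl ether of F4 F5. Dianion 9 is acylated by F5 to allyl (7S)-7-[3-methoxy-4-(triisopropylsilyloxy)phenyl]-2-(3-methylbut-2-en-1-yl)-3,5-dioxo-7-(triethylsilyloxy)heptanoate F6. p-TsOH in MeOH/CH2Cl2 should remove the TES group and cyclodehydrate to 11.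

Step 2. The cycloaddition may be slow with the electron-rich aldehyde, the facial selectivity may be poor, and the donor-substituted lactone may decarboxylate during isolation. The fallback sets out from 2, builds the stereocentre by an aldol reaction instead of a cycloaddition, and returns at 5. An asymmetric Mukaiyama aldol addition of 1-(tert-butylthio)-1-(trimethylsilyloxy)ethene to 2 under a chiral titanium(IV)–BINOL Lewis acid, with acidic work-up, should give S-tert-butyl (3S)-3-hydroxy-3-[3-methoxy-4-(triisopropylsilyloxy)phenyl]propanethioate F7. Thiophilic activation (Hg(OCOCF3)2, Na2HPO4, MeCN) closes the lactone by attack of the carbinol oxygen on the acyl carbon, with retention at the stereocentre, and the lactone is used cold and at once.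

**Further compounds**

F1 | step 7 | acyl imidazole of acid 15 | O=C(n3ccnc3)C(CC=C(C)C)C1=CC(=O)C[C@@H](c2ccc(O[Si](C(C)C)(C(C)C)C(C)C)c(OC)c2)O1
F2 | step 7 | methyl 2,4-bis(3-methylbut-2-en-1-yl)-3-oxo-4-{(2S)-2-[3-methoxy-4-(triisopropylsilyloxy)phenyl]-4-oxo-3,4-dihydro-2H-pyran-6-yl}butanoate | COC(=O)C(CC=C(C)C)C(=O)C(CC=C(C)C)C1=CC(=O)C[C@@H](c2ccc(O[Si](C(C)C)(C(C)C)C(C)C)c(OC)c2)O1
F3 | step 7 | (2S)-5,7-dihydroxy-2-[3-methoxy-4-(triisopropylsilyloxy)phenyl]-6,8-bis(3-methylbut-2-en-1-yl)chroman-4-one | COc1cc([C@@H]2CC(=O)c3c(O)c(CC=C(C)C)c(O)c(CC=C(C)C)c3O2)ccc1O[Si](C(C)C)(C(C)C)C(C)C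
F4 | step 4 | (3S)-3-hydroxy-N-methoxy-N-methyl-3-[3-methoxy-4-(triisopropylsilyloxy)phenyl]propanamide | CON(C)C(=O)C[C@H](O)c1ccc(O[Si](C(C)C)(C(C)C)C(C)C)c(OC)c1
F5 | step 4 | (3S)-N-methoxy-N-methyl-3-[3-methoxy-4-(triisopropylsilyloxy)phenyl]-3-(triethylsilyloxy)propanamide | CON(C)C(=O)C[C@H](O[Si](CC)(CC)CC)c1ccc(O[Si](C(C)C)(C(C)C)C(C)C)c(OC)c1
F6 | step 4 | allyl (7S)-7-[3-methoxy-4-(triisopropylsilyloxy)phenyl]-2-(3-methylbut-2-en-1-yl)-3,5-dioxo-7-(triethylsilyloxy)heptanoate | C=CCOC(=O)C(CC=C(C)C)C(=O)CC(=O)C[C@H](O[Si](CC)(CC)CC)c1ccc(O[Si](C(C)C)(C(C)C)C(C)C)c(OC)c1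
F7 | step 2 | S-tert-butyl (3S)-3-hydroxy-3-[3-methoxy-4-(triisopropylsilyloxy)phenyl]propanethioate | CC(C)(C)SC(=O)C[C@H](O)c1ccc(O[Si](C(C)C)(C(C)C)C(C)C)c(OC)c1
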